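**Retrosynthetic overview**

1. Ring A is a benzoic acid in which C1 (CO2H), C2 (OMe), C3 ((S)-carbinol chain) and C4 (H) are contiguous and map onto C3–C6 of a 3-carbomethoxy-4-methoxy-5-alkyl-2-pyrone, while C5 (H) and C6 (O–ring B) map onto the two carbons of an aryl ethynyl ether; the plan rests on this feature.
2. Key disconnection: ring A bonds C4–C5 and C1–C6, giving pyrone 10 and ring B ethynyl ether 21 (Diels–Alder, then loss of CO2); ring A is the last ring formed and arrives with the diaryl ether in place.
3. Pyrone 10 (its ring is formed first on that branch): Noyori reduction of keto ester 1 sets the only stereocenter; malonate C-acylation, enol O-methylation, aminomethylenation and lactonisation follow.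
4. Ethynyl ether 21: ring B is taken intact from creosol (ortho-formylation, methyl-to-benzyl exchange on the catechol oxygen, reduction and silylation, trichloroethylene, n-BuLi).
5. End game: SN2 demethylation of the shielded ester, hydrogenolysis of the benzyl ether, fluoride desilylation.

Key step: step 14

Remark: the enamine double bond of 9 and the two bridgehead carbons of 22 are written without descriptors, because both elements are erased in the same flask (lactonisation; loss of CO2).

**Route**

Step 1
Reactants: 1 methyl 5-methyl-3-oxohexanoate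
Product: 2 methyl (3S)-3-hydroxy-5-methylhexanoate
Conditions: H2 (50 atm), RuCl2[(S)-BINAP] (0.1 mol %), MeOH, 50 °C
Reagents that add atoms: none
Why: Noyori asymmetric hydrogenation of a β-keto ester, in which the substrate chelates the ruthenium–BINAP hydride through ketone and ester oxygens and hydride goes to one ketone face, (S)-BINAP being expected to give the 3S alcohol (the mirror of the known (R)-BINAP to (R)-3-hydroxyalkanoate correlation), which sets the only stereocenter of the target.

Step 2
Reactants: 2 methyl (3S)-3-hydroxy-5-methylhexanoate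
Product: 3 methyl (3S)-3-[(tert-butyldimethylsilyl)oxy]-5-methylhexanoate
Conditions: TBSCl, imidazole, DMF, 23 °C
Reagents that add atoms: tert-butyldimethylsilyl chloride, CC(C)(C)[Si](C)(C)Cl
Why: Standard silylation of a secondary alcohol (Corey conditions), which masks the carbinol for the basic and thermal steps that follow and does not touch the stereocenter.

Step 3
Reactants: 3 methyl (3S)-3-[(tert-butyldimethylsilyl)oxy]-5-methylhexanoate
Product: 4 (3S)-3-[(tert-butyldimethylsilyl)oxy]-5-methylhexanoic acid
Conditions: LiOH·H2O, THF–MeOH–H2O, 23 °C; then dilute HCl to pH 4, 0 °C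
Reagents that add atoms: lithium hydroxide, [Li+].[OH-]
Why: Saponification of an unhindered methyl ester at room temperature, mild enough that the β-silyloxy group should neither eliminate nor be cleaved, the acid being liberated at pH 4 to spare the silyl ether.

Step 4
Reactants: 4 (3S)-3-[(tert-butyldimethylsilyl)oxy]-5-methylhexanoic acid; 5 dimethyl malonate
Product: 7 dimethyl 2-[(3S)-3-[(tert-butyldimethylsilyl)oxy]-5-methylhexanoyl]propanedioate, via acid chloride 6 (not isolated)
Conditions: Me2C=C(Cl)NMe2, CH2Cl2, 0 °C; then 5, MgCl2, Et3N, MeCN, 0 → 23 °C; aq. HCl work-up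
Reagents that add atoms: none
Why: The neutral α-chloroenamine reagent converts the acid into acid chloride 6 without free HCl, and the magnesium enolate of dimethyl malonate (MgCl2 and Et3N, Rathke-type C-acylation) is acylated on carbon, the product being held as its magnesium chelate so that it is not acylated twice.

Step 5
Reactants: 7 dimethyl 2-[(3S)-3-[(tert-butyldimethylsilyl)oxy]-5-methylhexanoyl]propanedioate
Product: 8 dimethyl 2-[(3S)-3-[(tert-butyldimethylsilyl)oxy]-1-methoxy-5-methylhexylidene]propanedioate
Conditions: Me3SiCHN2, MeOH–PhMe (1:4), 0 → 23 °C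
Reagents that add atoms: trimethylsilyldiazomethane, C[Si](C)(C)C=[N+]=[N-]
Why: The acylmalonate is an acidic, enolised tricarbonyl compound, so the diazomethane equivalent should methylate the enol oxygen (O-methylation of an enol; C-methylation would need a quaternary carbon) under neutral conditions that leave the silyl ether alone.

Step 6
Reactants: 8 dimethyl 2-[(3S)-3-[(tert-butyldimethylsilyl)oxy]-1-methoxy-5-methylhexylidene]propanedioate
Product: 10 methyl 5-[(1S)-1-[(tert-butyldimethylsilyl)oxy]-3-methylbutyl]-4-methoxy-2-oxo-2H-pyran-3-carboxylate, via dienamine 9 (not isolated)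
Conditions: Me2NCH(OMe)2, PhMe, 85 °C; evaporate; then AcOH, THF–H2O, 45 °C
Reagents that add atoms: N,N-dimethylformamide dimethyl acetal, COC(OC)N(C)C; water, O
Why: Vinylogous aminomethylenation in which the γ-CH2 of the alkylidene malonate condenses with the formamide acetal to give push–pull dienamine 9, after which mild aqueous acid hydrolyses the enamine to the enol, whose oxygen closes onto the cis ester with loss of methanol (six-membered lactonisation driven by formation of the 2-pyrone), the carbinol carbon carrying no acidic hydrogen and so keeping its configuration.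

Step 7
Reactants: 11 creosol (2-methoxy-4-methylphenol)
Product: 12 2-hydroxy-3-methoxy-5-methylbenzaldehyde
Conditions: (CH2O)n, MgCl2, Et3N, MeCN, reflux; aq. HCl work-up
Reagents that add atoms: paraformaldehyde (formaldehyde unit), C=O
Why: Magnesium-mediated ortho-formylation (Casnati–Skattebøl), in which the magnesium phenoxide delivers formaldehyde to the only free ortho position, the para position being blocked by the methyl group, and a second formaldehyde oxidises the benzylic alkoxide to the aldehyde by hydride transfer.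

Step 8
Reactants: 12 2-hydroxy-3-methoxy-5-methylbenzaldehyde
Product: 13 2,3-dihydroxy-5-methylbenzaldehyde
Conditions: BBr3, CH2Cl2, −78 → 0 °C; then H2O
Reagents that add atoms: none
Why: Lewis acid demethylation of an aryl methyl ether with BBr3, which frees the catechol so that this oxygen can carry a removable benzyl group instead of a methyl group.

Step 9
Reactants: 13 2,3-dihydroxy-5-methylbenzaldehyde
Product: 14 3-(benzyloxy)-2-hydroxy-5-methylbenzaldehyde
Conditions: NaH (2.2 equiv), DMSO, 20 °C; BnBr (1.0 equiv); then aq. HCl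
Reagents that add atoms: benzyl bromide, BrCc1ccccc1
Why: Regioselective Williamson etherification through the dianion, in which the C2 phenoxide is conjugated with and chelated to the aldehyde, so the single equivalent of benzyl bromide should be taken by the more nucleophilic C3 phenoxide.

Step 10
Reactants: 14 3-(benzyloxy)-2-hydroxy-5-methylbenzaldehyde
Product: 15 2-(benzyloxy)-6-(hydroxymethyl)-4-methylphenol
Conditions: NaBH4, MeOH–THF, 0 °C
Reagents that add atoms: none
Why: Borohydride reduction of an aromatic aldehyde to the benzylic alcohol, with no other reducible group present.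

Step 11
Reactants: 15 2-(benzyloxy)-6-(hydroxymethyl)-4-methylphenol
Product: 16 2-(benzyloxy)-6-{[(tert-butyldimethylsilyl)oxy]methyl}-4-methylphenol
Conditions: TBSCl (1.05 equiv), imidazole, CH2Cl2, 0 °C
Reagents that add atoms: tert-butyldimethylsilyl chloride, CC(C)(C)[Si](C)(C)Cl
Why: Chemoselective silylation, in which one equivalent of silyl chloride should take the primary benzylic alcohol ahead of the hydrogen-bonded phenol flanked by two ortho substituents, as is usual for salicyl alcohols.

Step 12
Reactants: 16 2-(benzyloxy)-6-{[(tert-butyldimethylsilyl)oxy]methyl}-4-methylphenol; 17 trichloroethylene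
Product: 18 tert-butyl({3-(benzyloxy)-2-[(E)-1,2-dichloroethenyloxy]-5-methylphenyl}methoxy)dimethylsilane
Conditions: K2CO3, DMF, 70 °C
Reagents that add atoms: none
Why: Base converts trichloroethylene into dichloroacetylene, to which the phenoxide adds in anti fashion to give the (E)-1,2-dichlorovinyl ether, a standard entry to alkynyl ethers that tolerates the alkyl silyl ether and the benzyl ether.

Step 13
Reactants: 18 tert-butyl({3-(benzyloxy)-2-[(E)-1,2-dichloroethenyloxy]-5-methylphenyl}methoxy)dimethylsilane
Product: 21 tert-butyl{[3-(benzyloxy)-2-(ethynyloxy)-5-methylphenyl]methoxy}dimethylsilane, via chloroethynyl ether 19 (not isolated), via lithium acetylide 20 (not isolated)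
Conditions: n-BuLi (2.3 equiv), THF, −78 → −40 °C; then H2O, −78 °C; used at once
Reagents that add atoms: none
Why: n-BuLi removes the vinylic hydrogen and chloride is eliminated to give chloroalkyne 19, a second equivalent performs chlorine–lithium exchange to acetylide 20, and cold protonation gives the terminal aryl alkynyl ether (the established dichlorovinyl ether route), which is not stored because such alkynes oligomerise.

Step 14
Reactants: 10 methyl 5-[(1S)-1-[(tert-butyldimethylsilyl)oxy]-3-methylbutyl]-4-methoxy-2-oxo-2H-pyran-3-carboxylate; 21 tert-butyl{[3-(benzyloxy)-2-(ethynyloxy)-5-methylphenyl]methoxy}dimethylsilane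
Product: 23 methyl 6-[2-(benzyloxy)-6-{[(tert-butyldimethylsilyl)oxy]methyl}-4-methylphenoxy]-3-[(1S)-1-[(tert-butyldimethylsilyl)oxy]-3-methylbutyl]-2-methoxybenzoate, via bridged lactone 22 (not isolated)
Conditions: 21 (2.5 equiv, in portions), PhMe (1 M), 110 °C, sealed tube
Reagents that add atoms: none
Why: Inverse-electron-demand Diels–Alder reaction in which the electron-rich ethynyl ether 21 (largest HOMO coefficient on its terminal CH) adds across C3 and C6 of the electron-poor pyrone 10 (LUMO lowered by the C3 ester and the lactone carbonyl) to give the 2-oxabicyclo[2.2.2]octadienone 22, which expels CO2 by retro-Diels–Alder at the reaction temperature and leaves benzene ring A; the closest known reaction type is the cycloaddition of 3-carboalkoxy-2-pyrones with ynamines, alkynyl ethers and ketene acetals to give benzoates. Ring A is closed by an intermolecular [4+2] cycloaddition that forms C4–C5 and C1–C6 in one asynchronous event (terminal alkyne carbon to pyrone C6 leading), followed by excision of the lactone bridge. No stereocenter is created in the product, since the two bridgehead centers of 22 vanish on aromatisation and both diastereomers of 22 converge on 23, while the S carbinol from step 1 is a spectator under neutral, aprotic heating. The step needs regioselectivity (aryloxy carbon next to the ester carbon), secured by pairing the nucleophilic alkyne terminus with pyrone C6, the position vinylogous to both carbonyl groups, so that the oxygen-bearing alkyne carbon closes on C3. It also needs the alkyne to react with the diene faster than with itself; because the C4 methoxy group donates into the diene and slows the cycloaddition, the alkyne is used in excess, added in portions, at high concentration in a neutral hydrocarbon.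

Step 15
Reactants: 23 methyl 6-[2-(benzyloxy)-6-{[(tert-butyldimethylsilyl)oxy]methyl}-4-methylphenoxy]-3-[(1S)-1-[(tert-butyldimethylsilyl)oxy]-3-methylbutyl]-2-methoxybenzoate
Product: 24 6-[2-(benzyloxy)-6-{[(tert-butyldimethylsilyl)oxy]methyl}-4-methylphenoxy]-3-[(1S)-1-[(tert-butyldimethylsilyl)oxy]-3-methylbutyl]-2-methoxybenzoic acid
Conditions: NaSEt, DMF, 60 °C; then dilute HCl to pH 4
Reagents that add atoms: none
Why: The ester carbonyl is shielded by two ortho substituents, so the methyl ester is cleaved by SN2 attack of the thiolate on its O-methyl carbon (carboxylate as leaving group), a pathway much faster than attack on the aryl methyl ether at this temperature and harmless to silyl and benzyl ethers, and it is run while the ring B phenol is still benzylated so that no phenoxide can lactonise onto the ester.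

Step 16
Reactants: 24 6-[2-(benzyloxy)-6-{[(tert-butyldimethylsilyl)oxy]methyl}-4-methylphenoxy]-3-[(1S)-1-[(tert-butyldimethylsilyl)oxy]-3-methylbutyl]-2-methoxybenzoic acid
Product: 25 3-[(1S)-1-[(tert-butyldimethylsilyl)oxy]-3-methylbutyl]-6-[2-{[(tert-butyldimethylsilyl)oxy]methyl}-6-hydroxy-4-methylphenoxy]-2-methoxybenzoic acid
Conditions: H2 (1 atm), Pd/C, EtOAc, 23 °C
Reagents that add atoms: none
Why: Catalytic hydrogenolysis of the aryl benzyl ether over palladium on carbon in a neutral, non-alcoholic solvent, conditions under which the benzylic silyl ethers and the diaryl ether should persist.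

Step 17
Reactants: 25 3-[(1S)-1-[(tert-butyldimethylsilyl)oxy]-3-methylbutyl]-6-[2-{[(tert-butyldimethylsilyl)oxy]methyl}-6-hydroxy-4-methylphenoxy]-2-methoxybenzoic acid
Product: 26 3-[(1S)-1-hydroxy-3-methylbutyl]-6-[2-hydroxy-6-(hydroxymethyl)-4-methylphenoxy]-2-methoxybenzoic acid (CNP0221397.1)
Conditions: HF·pyridine, pyridine, THF, 0 → 23 °C
Reagents that add atoms: none
Why: Fluoride cleaves both silicon–oxygen bonds under buffered, near-neutral conditions that should not ionise the electron-rich benzylic carbinol, so the target is delivered with the S configuration intact.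

**Compound list**

1 | methyl 5-methyl-3-oxohexanoate | COC(=O)CC(=O)CC(C)C | starting material
2 | methyl (3S)-3-hydroxy-5-methylhexanoate | COC(=O)C[C@@H](O)CC(C)C | intermediate
3 | methyl (3S)-3-[(tert-butyldimethylsilyl)oxy]-5-methylhexanoate | COC(=O)C[C@@H](O[Si](C)(C)C(C)(C)C)CC(C)C | intermediate
4 | (3S)-3-[(tert-butyldimethylsilyl)oxy]-5-methylhexanoic acid | OC(=O)C[C@@H](O[Si](C)(C)C(C)(C)C)CC(C)C | intermediate
5 | dimethyl malonate | COC(=O)CC(=O)OC | starting material
6 | (3S)-3-[(tert-butyldimethylsilyl)oxy]-5-methylhexanoyl chloride | ClC(=O)C[C@@H](O[Si](C)(C)C(C)(C)C)CC(C)C | intermediate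
7 | dimethyl 2-[(3S)-3-[(tert-butyldimethylsilyl)oxy]-5-methylhexanoyl]propanedioate | COC(=O)C(C(=O)OC)C(=O)C[C@@H](O[Si](C)(C)C(C)(C)C)CC(C)C | intermediate
8 | dimethyl 2-[(3S)-3-[(tert-butyldimethylsilyl)oxy]-1-methoxy-5-methylhexylidene]propanedioate | COC(=O)C(C(=O)OC)=C(OC)C[C@@H](O[Si](C)(C)C(C)(C)C)CC(C)C | intermediate
9 | dimethyl 2-{2-[(1S)-1-[(tert-butyldimethylsilyl)oxy]-3-methylbutyl]-3-(dimethylamino)-1-methoxyprop-2-en-1-ylidene}propanedioate | COC(=O)C(C(=O)OC)=C(OC)C(=CN(C)C)[C@@H](O[Si](C)(C)C(C)(C)C)CC(C)C | intermediate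
10 | methyl 5-[(1S)-1-[(tert-butyldimethylsilyl)oxy]-3-methylbutyl]-4-methoxy-2-oxo-2H-pyran-3-carboxylate | COC(=O)c1c(OC)c([C@@H](O[Si](C)(C)C(C)(C)C)CC(C)C)coc1=O | intermediate
11 | creosol (2-methoxy-4-methylphenol) | COc1cc(C)ccc1O | starting material
12 | 2-hydroxy-3-methoxy-5-methylbenzaldehyde | COc1cc(C)cc(C=O)c1O | intermediate
13 | 2,3-dihydroxy-5-methylbenzaldehyde | Cc1cc(O)c(O)c(C=O)c1 | intermediate
14 | 3-(benzyloxy)-2-hydroxy-5-methylbenzaldehyde | Cc1cc(OCc2ccccc2)c(O)c(C=O)c1 | intermediate
15 | 2-(benzyloxy)-6-(hydroxymethyl)-4-methylphenol | Cc1cc(CO)c(O)c(OCc2ccccc2)c1 | intermediate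
16 | 2-(benzyloxy)-6-{[(tert-butyldimethylsilyl)oxy]methyl}-4-methylphenol | Cc1cc(CO[Si](C)(C)C(C)(C)C)c(O)c(OCc2ccccc2)c1 | intermediate
17 | trichloroethylene | ClC=C(Cl)Cl | starting material
18 | tert-butyl({3-(benzyloxy)-2-[(E)-1,2-dichloroethenyloxy]-5-methylphenyl}methoxy)dimethylsilane | Cl/C=C(/Cl)Oc1c(OCc2ccccc2)cc(C)cc1CO[Si](C)(C)C(C)(C)C | intermediate
19 | tert-butyl({3-(benzyloxy)-2-[(chloroethynyl)oxy]-5-methylphenyl}methoxy)dimethylsilane | ClC#COc1c(OCc2ccccc2)cc(C)cc1CO[Si](C)(C)C(C)(C)C | intermediate
20 | lithium 2-[2-(benzyloxy)-6-{[(tert-butyldimethylsilyl)oxy]methyl}-4-methylphenoxy]ethynide | [Li]C#COc1c(OCc2ccccc2)cc(C)cc1CO[Si](C)(C)C(C)(C)C | intermediate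
21 | tert-butyl{[3-(benzyloxy)-2-(ethynyloxy)-5-methylphenyl]methoxy}dimethylsilane | C#COc1c(OCc2ccccc2)cc(C)cc1CO[Si](C)(C)C(C)(C)C | intermediate
22 | methyl 8-[2-(benzyloxy)-6-{[(tert-butyldimethylsilyl)oxy]methyl}-4-methylphenoxy]-6-[(1S)-1-[(tert-butyldimethylsilyl)oxy]-3-methylbutyl]-5-methoxy-3-oxo-2-oxabicyclo[2.2.2]octa-5,7-diene-4-carboxylate (both bridgehead configurations) | COC(=O)C12C(=O)OC(C=C1Oc3c(OCc4ccccc4)cc(C)cc3CO[Si](C)(C)C(C)(C)C)C([C@@H](O[Si](C)(C)C(C)(C)C)CC(C)C)=C2OC | intermediate
23 | methyl 6-[2-(benzyloxy)-6-{[(tert-butyldimethylsilyl)oxy]methyl}-4-methylphenoxy]-3-[(1S)-1-[(tert-butyldimethylsilyl)oxy]-3-methylbutyl]-2-methoxybenzoate | COC(=O)c1c(OC)c([C@@H](O[Si](C)(C)C(C)(C)C)CC(C)C)ccc1Oc1c(OCc2ccccc2)cc(C)cc1CO[Si](C)(C)C(C)(C)C | intermediate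
24 | 6-[2-(benzyloxy)-6-{[(tert-butyldimethylsilyl)oxy]methyl}-4-methylphenoxy]-3-[(1S)-1-[(tert-butyldimethylsilyl)oxy]-3-methylbutyl]-2-methoxybenzoic acid | COc1c([C@@H](O[Si](C)(C)C(C)(C)C)CC(C)C)ccc(Oc2c(OCc3ccccc3)cc(C)cc2CO[Si](C)(C)C(C)(C)C)c1C(=O)O | intermediate
25 | 3-[(1S)-1-[(tert-butyldimethylsilyl)oxy]-3-methylbutyl]-6-[2-{[(tert-butyldimethylsilyl)oxy]methyl}-6-hydroxy-4-methylphenoxy]-2-methoxybenzoic acid | COc1c([C@@H](O[Si](C)(C)C(C)(C)C)CC(C)C)ccc(Oc2c(O)cc(C)cc2CO[Si](C)(C)C(C)(C)C)c1C(=O)O | intermediate
26 | 3-[(1S)-1-hydroxy-3-methylbutyl]-6-[2-hydroxy-6-(hydroxymethyl)-4-methylphenoxy]-2-methoxybenzoic acid (CNP0221397.1) | COc1c([C@@H](O)CC(C)C)ccc(Oc2c(O)cc(C)cc2CO)c1C(=O)O | target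

**Step count**

Total: 17 steps. Longest linear sequence: 11 steps (steps 7–17, from creosol); the pyrone branch is 10 steps (steps 1–6 and 14–17).

**Steps most likely to fail, with fallbacks**

Step 14 (key cycloaddition). The ethynyl ether may be consumed by self-condensation or thermal decay before it engages the diene, which is slowed by the C4 methoxy group. The fallback keeps the pyrone-to-arene construction of ring A but makes the ether bond afterwards; it sets out from pyrone 10 and phenol 16 and returns at 23. Heating 10 with 1,1-bis(trimethylsilyloxy)ethene in toluene should give, by the same inverse-demand cycloaddition with loss of CO2 and trimethylsilanol, methyl 3-[(1S)-1-[(tert-butyldimethylsilyl)oxy]-3-methylbutyl]-2-methoxy-6-[(trimethylsilyl)oxy]benzoate F1. Brief K2CO3 in MeOH should free the salicylate phenol, methyl 3-[(1S)-1-[(tert-butyldimethylsilyl)oxy]-3-methylbutyl]-6-hydroxy-2-methoxybenzoate F2. Tf2O and pyridine would convert it into methyl 3-[(1S)-1-[(tert-butyldimethylsilyl)oxy]-3-methylbutyl]-2-methoxy-6-[(trifluoromethanesulfonyl)oxy]benzoate F3. Palladium-catalysed C–O coupling of F3 with phenol 16 (Pd(OAc)2, 2-(di-tert-butylphosphino)-2',4',6'-triisopropylbiphenyl, K3PO4, toluene, 100 °C) would then give 23.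

Step 6 (aminomethylenation and lactonisation). β-Elimination of silanol from the γ-carbanion or from the enamine, or loss of the silyl ether during the acid treatment, may divert the material. The fallback introduces the pyrone C6 carbon as a masked formyl group at the ester stage, so that no vinylogous deprotonation is needed; it sets out from ester 3 and returns at 10.
- Enolisation of 3 (LDA, Me3SiCl, THF, −78 °C) should give the silyl ketene acetal, tert-butyl{[(3S)-1-methoxy-5-methyl-1-[(trimethylsilyl)oxy]hex-1-en-3-yl]oxy}dimethylsilane F4.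
- Mukaiyama-type alkylation with HC(OMe)3 and catalytic Me3SiOTf in CH2Cl2 at −78 °C should give methyl (3S)-3-[(tert-butyldimethylsilyl)oxy]-2-(dimethoxymethyl)-5-methylhexanoate F5 (both C2 epimers, that center being erased later).
- LiOH would give (3S)-3-[(tert-butyldimethylsilyl)oxy]-2-(dimethoxymethyl)-5-methylhexanoic acid F6.
- The α-chloroenamine reagent would give (3S)-3-[(tert-butyldimethylsilyl)oxy]-2-(dimethoxymethyl)-5-methylhexanoyl chloride F7.
- Acylation of dimethyl malonate 5 (MgCl2, Et3N) would give dimethyl 2-[(3S)-3-[(tert-butyldimethylsilyl)oxy]-2-(dimethoxymethyl)-5-methylhexanoyl]propanedioate F8.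
- Me3SiCHN2 would give dimethyl 2-[(3S)-3-[(tert-butyldimethylsilyl)oxy]-2-(dimethoxymethyl)-1-methoxy-5-methylhexylidene]propanedioate F9.
- Pyridinium p-toluenesulfonate in wet acetone at 50 °C should unmask the acetal and close the enol lactone with loss of methanol to give 10.

Step 13 (ethynyl ether formation). The terminal alkynyl ether may hydrate or oligomerise during aqueous work-up and concentration. The fallback stores the alkyne as a C-silyl derivative and frees it only in front of the cycloaddition; it sets out from 18 and returns at 21. Acetylide 20, generated from 18 as in step 13, would be quenched with Me3SiCl instead of water to give tert-butyl{[3-(benzyloxy)-5-methyl-2-{[(trimethylsilyl)ethynyl]oxy}phenyl]methoxy}dimethylsilane F10, which should survive chromatography and storage. K2CO3 in MeOH at 0 °C, directly before step 14, would remove the C-silyl group and give 21.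

**Further compounds**

F1 | step 14 | methyl 3-[(1S)-1-[(tert-butyldimethylsilyl)oxy]-3-methylbutyl]-2-methoxy-6-[(trimethylsilyl)oxy]benzoate | COC(=O)c1c(O[Si](C)(C)C)ccc([C@@H](O[Si](C)(C)C(C)(C)C)CC(C)C)c1OC
F2 | step 14 | methyl 3-[(1S)-1-[(tert-butyldimethylsilyl)oxy]-3-methylbutyl]-6-hydroxy-2-methoxybenzoate | COC(=O)c1c(O)ccc([C@@H](O[Si](C)(C)C(C)(C)C)CC(C)C)c1OC
F3 | step 14 | methyl 3-[(1S)-1-[(tert-butyldimethylsilyl)oxy]-3-methylbutyl]-2-methoxy-6-[(trifluoromethanesulfonyl)oxy]benzoate | COC(=O)c1c(OS(=O)(=O)C(F)(F)F)ccc([C@@H](O[Si](C)(C)C(C)(C)C)CC(C)C)c1OC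
F4 | step 6 | tert-butyl{[(3S)-1-methoxy-5-methyl-1-[(trimethylsilyl)oxy]hex-1-en-3-yl]oxy}dimethylsilane | COC(O[Si](C)(C)C)=C[C@@H](O[Si](C)(C)C(C)(C)C)CC(C)C
F5 | step 6 | methyl (3S)-3-[(tert-butyldimethylsilyl)oxy]-2-(dimethoxymethyl)-5-methylhexanoate | COC(=O)C(C(OC)OC)[C@@H](O[Si](C)(C)C(C)(C)C)CC(C)C
F6 | step 6 | (3S)-3-[(tert-butyldimethylsilyl)oxy]-2-(dimethoxymethyl)-5-methylhexanoic acid | OC(=O)C(C(OC)OC)[C@@H](O[Si](C)(C)C(C)(C)C)CC(C)C
F7 | step 6 | (3S)-3-[(tert-butyldimethylsilyl)oxy]-2-(dimethoxymethyl)-5-methylhexanoyl chloride | ClC(=O)C(C(OC)OC)[C@@H](O[Si](C)(C)C(C)(C)C)CC(C)C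
F8 | step 6 | dimethyl 2-[(3S)-3-[(tert-butyldimethylsilyl)oxy]-2-(dimethoxymethyl)-5-methylhexanoyl]propanedioate | COC(=O)C(C(=O)OC)C(=O)C(C(OC)OC)[C@@H](O[Si](C)(C)C(C)(C)C)CC(C)C
F9 | step 6 | dimethyl 2-[(3S)-3-[(tert-butyldimethylsilyl)oxy]-2-(dimethoxymethyl)-1-methoxy-5-methylhexylidene]propanedioate | COC(=O)C(C(=O)OC)=C(OC)C(C(OC)OC)[C@@H](O[Si](C)(C)C(C)(C)C)CC(C)C
F10 | step 13 | tert-butyl{[3-(benzyloxy)-5-methyl-2-{[(trimethylsilyl)ethynyl]oxy}phenyl]methoxy}dimethylsilane | C[Si](C)(C)C#COc1c(OCc2ccccc2)cc(C)cc1CO[Si](C)(C)C(C)(C)C
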